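Remark: the ring is numbered as in 2-hydroxy-5-methoxy-3-pentadecyl-1,4-benzoquinone (C1 and C4 carbonyl, C2 hydroxy, C3 pentadecyl, C5 methoxy, C6 H). The target has no stereocentre, and the enol ether geometries of the intermediates have no consequence for it.

**Retrosynthetic overview**
- The hydroxyquinone ring is the enol tautomer of a cyclohex-5-ene-1,2,4-trione. C1–C2 is an oxalyl unit, and C3 lies alpha to the C4 carbonyl of a four-carbon unit C3–C4–C5–C6 oxygenated at C4 and C5. C3 is therefore a latent enol nucleophile and C2 an acyl electrophile, already at the final oxidation level.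
- The ring is cut at C6–C1 and C2–C3 into oxalyl chloride and a 2-methoxy-3-silyloxy-1,3-diene. The C5 methyl ether is carried as a methyl enol ether and the C4 oxygen as a silyl enol ether, so the placement of OMe against OH is fixed by the diene.
- Forward, the oxalyl unit is attached at C6 first, and the only ring is then closed by C-acylation at C3, which forms the C2–C3 bond.
- The diene comes from 3,3-dimethoxybutan-2-one and 1-bromopentadecane by enolate alkylation and a one-flask silyl enol ether formation with loss of methanol from the ketal.

Key step: step 3

**Step 1**
Reactants: 1 3,3-dimethoxybutan-2-one; 2 1-bromopentadecane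
Product: 3 2,2-dimethoxynonadecan-3-one
Conditions: 1 (1.5 equiv), LiN(i-Pr)2 (1.5 equiv), THF, –78 °C; then 2 (1.0 equiv), DMPU, n-Bu4NI (cat.), –78 °C → rt
Reagents that add atoms: none
Why: Kinetic lithium enolate alkylation (SN2) in which only the acetyl methyl group of 1 can be deprotonated, the ketal carbon blocking the other side, and an excess of enolate over 2 should limit a second alkylation.

**Step 2**
Reactants: 3 2,2-dimethoxynonadecan-3-one
Product: 5 (3Z)-2-methoxy-3-(trimethylsilyloxy)nonadeca-1,3-diene, via silyl enol ether ketal 4 (not isolated)
Conditions: Me3SiOSO2CF3 (2.3 equiv), i-Pr2NEt (2.6 equiv), CH2Cl2, –20 °C → rt; pentane extraction without aqueous work-up, used crude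
Reagents that add atoms: trimethylsilyl trifluoromethanesulfonate, C[Si](C)(C)OS(=O)(=O)C(F)(F)F
Why: Soft enolisation with silyl triflate and amine should give the thermodynamically favoured (Z)-silyl enol ether 4, whose ketal is then ionised by the silyl triflate to a methoxy-stabilised 2-silyloxyallyl cation that loses a proton from the adjacent methyl group to the hindered amine (ketal-to-enol-ether elimination).

**Step 3**
Reactants: 5 (3Z)-2-methoxy-3-(trimethylsilyloxy)nonadeca-1,3-diene; 6 oxalyl chloride
Product: 9 2-hydroxy-5-methoxy-3-pentadecylcyclohexa-2,5-diene-1,4-dione, via dienoyl chloride 7 (not isolated), via cyclohexenetrione 8 (not isolated)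
Conditions: 5 added slowly to 6 (1.05 equiv) and 2,6-di-tert-butyl-4-methylpyridine (1.1 equiv), CH2Cl2, –78 °C; then Me3SiOSO2CF3 (0.2 equiv), –78 °C → rt; 1 M HCl work-up
Reagents that add atoms: none
Why: Proposed new method: a formal [4+2] double C-acylation of a 2-methoxy-3-silyloxy-1,3-diene by oxalyl chloride, in which the unhindered, methoxy-activated CH2 terminus is acylated first (the proton goes to the pyridine base) to give acid chloride 7, and the silyl enol ether carbon then attacks the acid chloride carbon under silyl triflate catalysis with loss of Me3SiCl, which forms the C2–C3 bond and closes the ring to trione 8; enolisation of the C3–H between the C2 and C4 carbonyl groups then gives the vinylogous acid 9 at the final oxidation level. The closest known reaction types are the acylation of alkyl enol ethers with oxalyl chloride, the silyl-triflate-catalysed cyclisation of bis(silyl enol ethers) with oxalyl chloride and the Mukaiyama-type C-acylation of silyl enol ethers with acid chlorides. The six-membered carbocycle is closed in a 6-(enolendo)-exo-trig mode at the acyl carbon, and the (3E) geometry of 7, which places the acid chloride cis to the silyl enol ether, should be reached by acid-catalysed equilibration of the beta-methoxy enone. No stereocentre has to be controlled, because the C3 centre of 8 is lost on enolisation and the enol ether geometries disappear. The step needs site selectivity in the first acylation, C- over O-acylation in the closure and a 1:1 union of the halves; these should be secured by the unsubstituted CH2 terminus against the alkyl-substituted, silyl-shielded terminus, by the carbon nucleophilicity of silyl enol ethers towards acid chlorides together with the stability of the quinone, and by slow addition of 5 to 6 with the Lewis acid added only afterwards.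

**Compound list**
1 | 3,3-dimethoxybutan-2-one | CC(=O)C(C)(OC)OC | starting material
2 | 1-bromopentadecane | CCCCCCCCCCCCCCCBr | starting material
3 | 2,2-dimethoxynonadecan-3-one | CCCCCCCCCCCCCCCCC(=O)C(C)(OC)OC | intermediate
4 | (3Z)-2,2-dimethoxy-3-(trimethylsilyloxy)nonadec-3-ene | CC(OC)(OC)/C(O[Si](C)(C)C)=C/CCCCCCCCCCCCCCC | intermediate
5 | (3Z)-2-methoxy-3-(trimethylsilyloxy)nonadeca-1,3-diene | C=C(OC)/C(O[Si](C)(C)C)=C/CCCCCCCCCCCCCCC | intermediate
6 | oxalyl chloride | ClC(=O)C(=O)Cl | starting material
7 | (3E,5Z)-4-methoxy-2-oxo-5-(trimethylsilyloxy)henicosa-3,5-dienoyl chloride | ClC(=O)C(=O)/C=C(OC)\C(O[Si](C)(C)C)=C\CCCCCCCCCCCCCCC | intermediate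
8 | 5-methoxy-3-pentadecylcyclohex-5-ene-1,2,4-trione (racemic, transient) | CCCCCCCCCCCCCCCC1C(=O)C(=O)C=C(OC)C1=O | intermediate
9 | 2-hydroxy-5-methoxy-3-pentadecylcyclohexa-2,5-diene-1,4-dione | CCCCCCCCCCCCCCCC1=C(O)C(=O)C=C(OC)C1=O | target

Total step count: 3
Longest linear sequence: 3 steps (1 and 2 → 3 → 5 → 9)

**Steps most likely to fail**

Step 3 (proposed new method). The double acylation may go astray in several ways:
- first attack through the silyl enol ether terminus;
- O-acylation in the closure to an enol lactone;
- bridging of two diene molecules by one oxalyl unit;
- protodesilylation before closure;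
- conversion of the vinylogous acid into its acid chloride by surplus reagent.

The fallback is the established arene route. It sets out from compound 2 and comes back at compound 9. Commercial 1,2,4,5-tetramethoxybenzene would be lithiated (n-BuLi, THF, 0 °C) and alkylated with 2 to give 1,2,4,5-tetramethoxy-3-pentadecylbenzene F1. Oxidative demethylation with (NH4)2Ce(NO3)6 in MeCN–H2O should give 2,5-dimethoxy-3-pentadecylcyclohexa-2,5-diene-1,4-dione F2. Acid hydrolysis (HClO4, aqueous dioxane, rt) should then cleave preferentially the methoxy group flanked by the alkyl chain, which is twisted out of conjugation, and deliver 9.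

Step 2. The allyl cation may lose its proton from the chain side instead of the methyl group, giving an isomeric conjugated diene. Ketal ionisation may be incomplete, or the silyl enol ether may be hydrolysed during isolation. The fallback fixes the regiochemistry of proton loss before any silyl enol ether exists. It sets out from compound 3 and comes back at compound 5. Acid-catalysed thermal loss of methanol (anhydrous TsOH cat., toluene, reflux, MeOH distilled off) should give 2-methoxynonadec-1-en-3-one F3; in the keto ketal only the methyl group can lose the proton. Kinetic enolate trapping at the single enolisable position (LiN(i-Pr)2, Me3SiCl, THF, –78 °C) should then give 5.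

Step 1. Alkylation of the lithium enolate by the unactivated long-chain bromide may be slow, so that proton exchange between product and enolate leads to a second alkylation. The fallback is alkylation of a metalated hydrazone. It sets out from compound 1, uses compound 2 and comes back at compound 3. Condensation of 1 with Me2NNH2 (AcOH cat., EtOH, reflux) should give (E)-2-(3,3-dimethoxybutan-2-ylidene)-1,1-dimethylhydrazine F4. Deprotonation (LiN(i-Pr)2, THF, 0 °C) and clean monoalkylation with 2 should give (E)-2-(2,2-dimethoxynonadecan-3-ylidene)-1,1-dimethylhydrazine F5. Mild two-phase hydrolysis (aqueous oxalic acid, Et2O, rt), which the alpha-keto ketal should survive, returns 3.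

**Further compounds**
F1 | step 3 | 1,2,4,5-tetramethoxy-3-pentadecylbenzene | CCCCCCCCCCCCCCCc1c(OC)c(OC)cc(OC)c1OC
F2 | step 3 | 2,5-dimethoxy-3-pentadecylcyclohexa-2,5-diene-1,4-dione | CCCCCCCCCCCCCCCC1=C(OC)C(=O)C=C(OC)C1=O
F3 | step 2 | 2-methoxynonadec-1-en-3-one | C=C(OC)C(=O)CCCCCCCCCCCCCCCC
F4 | step 1 | (E)-2-(3,3-dimethoxybutan-2-ylidene)-1,1-dimethylhydrazine | C/C(=N\N(C)C)C(C)(OC)OC
F5 | step 1 | (E)-2-(2,2-dimethoxynonadecan-3-ylidene)-1,1-dimethylhydrazine | CCCCCCCCCCCCCCCC/C(=N\N(C)C)C(C)(OC)OC
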